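**Retrosynthetic overview**
- The target is two (2S)-naringenin units joined by a diaryl ether between the 4'-oxygen of ring B of unit 1 and C6 of ring A of unit 2. All five phenols are carried as benzyl ethers and freed last.
- Unit 1 is disconnected at C2–C1' (ring B): asymmetric conjugate addition of the arylboronic acid that already carries complete unit 2 to 5,7-bis(benzyloxy)chromone.
- Unit 2 carries the strategy. Its C2 is bonded to O1 and to the 4-oxyphenyl ring B (a latent oxocarbenium carbon), and C3 is alpha to the C4 ketone. The C2–C3 bond is therefore made by closing the enol silane of the ring-A acetophenone onto an aryloxy oxocarbenium ion under a chiral counteranion. The ion is released from an O-aryl O-pivaloyl acetal rather than an alkyl aryl acetal, so that only the wanted C–O bond ionises.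
- Ring A comes from phloroacetophenone: dibenzylation, para-hydroxylation, O-arylation of the new hydroxyl (the later C6–O–aryl link), then acyloxybenzylation of the chelated hydroxyl (the later O1).
- Ring order: ring C of unit 2 (step 7), then the pyranone ring of unit 1 (chromone in step 10, its C2 centre in step 11).

Key step: step 7

Remark: the chiral acid (step 7) is defined as the antipode that gives (2S)-12, and the configuration of the pyridine-oxazoline ligand (step 11) given below is the one expected to lead to the (2S) centre; each choice is to be fixed on model substrates, and both antipodes are equally accessible.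

**Step 1**
Reactants: 1 2,4,6-trihydroxyacetophenone
Product: 2 4,6-bis(benzyloxy)-2-hydroxyacetophenone
Conditions: BnBr (2.1 equiv), K2CO3, DMF, rt
Reagents that add atoms: benzyl bromide, BrCc1ccccc1
Why: Williamson etherification: the 4-OH and one ortho OH are benzylated, while the second ortho OH stays hydrogen-bonded to the acetyl group and should remain free with this stoichiometry.

**Step 2**
Reactants: 2 4,6-bis(benzyloxy)-2-hydroxyacetophenone
Product: 4 4,6-bis(benzyloxy)-2,5-dihydroxyacetophenone, via potassium aryl sulfate 3 (not isolated)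
Conditions: K2S2O8, aq NaOH, pyridine, 0 °C to rt, N2; then aq HCl, 60 °C
Reagents that add atoms: potassium peroxodisulfate, [K+].[K+].[O-]S(=O)(=O)OOS(=O)(=O)[O-]
Why: Elbs persulfate oxidation: the phenoxide of 2 is sulfated at its free para carbon C5 and acid hydrolysis of aryl sulfate 3 should release the hydroquinone, the new oxygen being the later C6 oxygen of unit 2.

**Step 3**
Reactants: 4 4,6-bis(benzyloxy)-2,5-dihydroxyacetophenone; 5 bis(4-bromophenyl)iodonium trifluoromethanesulfonate
Product: 6 4,6-bis(benzyloxy)-5-(4-bromophenoxy)-2-hydroxyacetophenone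
Conditions: K2CO3 (1.1 equiv), MeCN, 40 °C, N2
Reagents that add atoms: none
Why: O-arylation of a phenol with a diaryliodonium salt (ligand coupling at trivalent iodine): the non-chelated 5-OH is the more nucleophilic oxygen, two ortho substituents and the aryl bromide are tolerated, and unlike a copper/air coupling the method should not oxidise the hydroquinone to the quinone.

**Step 4**
Reactants: 7 4-(benzyloxy)benzaldehyde
Product: 8 chloro[4-(benzyloxy)phenyl]methyl 2,2-dimethylpropanoate (racemic)
Conditions: t-BuCOCl (0.95 equiv), ZnCl2 (2 mol%), CH2Cl2, 0 °C to rt; filtered, concentrated, used at once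
Reagents that add atoms: pivaloyl chloride, CC(C)(C)C(=O)Cl
Why: Zinc chloride catalysed addition of an acyl chloride across an aldehyde carbonyl is the standard entry to alpha-chloroalkyl esters and should give the acyloxybenzylating agent.

**Step 5**
Reactants: 6 4,6-bis(benzyloxy)-5-(4-bromophenoxy)-2-hydroxyacetophenone; 8 chloro[4-(benzyloxy)phenyl]methyl 2,2-dimethylpropanoate
Product: 9 [2-acetyl-3,5-bis(benzyloxy)-4-(4-bromophenoxy)phenoxy][4-(benzyloxy)phenyl]methyl 2,2-dimethylpropanoate (racemic at the acetal carbon)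
Conditions: Cs2CO3, MeCN, 0 °C; chromatography on Et3N-deactivated silica
Reagents that add atoms: none
Why: O-alkylation of a phenoxide with an alpha-chloroalkyl ester (acyloxyalkylation) should be fast because the chloride is doubly activated, and the hindered pivalate carbonyl suppresses acyl transfer to the phenoxide.

**Step 6**
Reactants: 9 [2-acetyl-3,5-bis(benzyloxy)-4-(4-bromophenoxy)phenoxy][4-(benzyloxy)phenyl]methyl 2,2-dimethylpropanoate
Product: 10 {3,5-bis(benzyloxy)-4-(4-bromophenoxy)-2-[1-(tert-butyldimethylsilyloxy)ethenyl]phenoxy}[4-(benzyloxy)phenyl]methyl 2,2-dimethylpropanoate (racemic at the acetal carbon)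
Conditions: TBSCl (1.5 equiv) present, KN(SiMe3)2 (1.2 equiv) added, THF, −78 °C; filtration through basic alumina
Reagents that add atoms: tert-butyldimethylsilyl chloride, CC(C)(C)[Si](C)(C)Cl
Why: Kinetic enolisation of the methyl ketone and O-silylation of the potassium enolate under internal-quench conditions should give the enol silane, since the pivalate has no alpha hydrogen and no silyl triflate is present that could ionise the mixed acetal.

**Step 7**
Reactants: 10 {3,5-bis(benzyloxy)-4-(4-bromophenoxy)-2-[1-(tert-butyldimethylsilyloxy)ethenyl]phenoxy}[4-(benzyloxy)phenyl]methyl 2,2-dimethylpropanoate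
Product: 12 (2S)-5,7-bis(benzyloxy)-2-[4-(benzyloxy)phenyl]-6-(4-bromophenoxy)chroman-4-one, via aryloxy oxocarbenium ion 11 (not isolated)
Conditions: chiral imidodiphosphorimidate acid HN[P(=NSO2CF3)(O2C20H10Ar2)]2 (O2C20H10Ar2 = 3,3'-diaryl-1,1'-binaphthalene-2,2'-diolate, Ar = 3,5-(CF3)2C6H3; 5 mol%, enantiomer chosen for the (2S) ketone), CH2=C(CH3)CH2SiMe3 (5 mol%, activator), toluene, −60 °C, 0.02 M
Reagents that add atoms: none
Why: Proposed new method: the acid, silylated in the flask by the allylsilane, passes its silyl group to the pivalate carbonyl oxygen of 10, the most Lewis basic site, the silyl pivalate leaves, and the 4-benzyloxyphenyl-stabilised aryloxy oxocarbenium ion 11 (O1=C2) stays paired with the chiral anion. C3 of the enol silane then adds to C2 and the resulting silyloxycarbenium ion returns its silyl group to the anion, which should give ketone 12 directly and regenerate the silylated catalyst. The closest known reactions are imidodiphosphorimidate-catalysed Mukaiyama-type additions of enol silanes to oxocarbenium ions released from lactol acetates and acetals, and Lewis acid promoted enol silane Prins and Petasis–Ferrier closures to tetrahydropyran-4-ones; the intramolecular closure onto an acyclic aryloxy oxocarbenium ion to form a flavanone has not been shown. Ring C closes in a 6-endo-trig mode at the O1=C2 bond (6-enolendo for the nucleophile), the only ring size the tether allows. The C2 centre is set by the confined chiral counteranion, which should shield one face of the planar oxocarbenium ion, the racemic acetal centre being erased on ionisation. The step needs ionisation at the right C–O bond, which an alkoxy leaving group would not secure because acid opens alkyl aryl acetals mainly at the C–OAr bond, whereas the acyloxy group is both the more basic site and the better nucleofuge; and since neither a phenoxide nor a chalcone is formed, ring C should not reopen and the aryloxy group should stay at C6.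

**Step 8**
Reactants: 12 (2S)-5,7-bis(benzyloxy)-2-[4-(benzyloxy)phenyl]-6-(4-bromophenoxy)chroman-4-one
Product: 13 (2S)-5,7-bis(benzyloxy)-2-[4-(benzyloxy)phenyl]-6-[4-(4,4,5,5-tetramethyl-1,3,2-dioxaborolan-2-yl)phenoxy]chroman-4-one
Conditions: B2pin2, PdCl2(dppf) (dppf = 1,1'-bis(diphenylphosphino)ferrocene; 5 mol%), KOAc, 1,4-dioxane, 85 °C
Reagents that add atoms: bis(pinacolato)diboron, CC1(C)OB(OC1(C)C)B1OC(C)(C)C(C)(C)O1
Why: Miyaura borylation of the aryl bromide through zerovalent palladium uses only the weak base potassium acetate, which should neither open ring C nor touch C2 of the 5-O-benzylated flavanone.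

**Step 9**
Reactants: 13 (2S)-5,7-bis(benzyloxy)-2-[4-(benzyloxy)phenyl]-6-[4-(4,4,5,5-tetramethyl-1,3,2-dioxaborolan-2-yl)phenoxy]chroman-4-one
Product: 14 {4-[((2S)-5,7-bis(benzyloxy)-2-[4-(benzyloxy)phenyl]-4-oxochroman-6-yl)oxy]phenyl}boronic acid
Conditions: NaIO4, NH4OAc, acetone/H2O, rt
Reagents that add atoms: water, O
Why: Oxidative hydrolysis of a pinacol boronate: periodate cleaves the pinacol released in the hydrolysis equilibrium at near-neutral pH, which should give the free boronic acid needed for transmetalation to divalent palladium.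

**Step 10**
Reactants: 2 4,6-bis(benzyloxy)-2-hydroxyacetophenone
Product: 16 5,7-bis(benzyloxy)-4H-chromen-4-one, via enaminone 15 (not isolated)
Conditions: Me2NCH(OMe)2, toluene, 100 °C; then conc. HCl, CH2Cl2, 40 °C
Reagents that add atoms: N,N-dimethylformamide dimethyl acetal, COC(OC)N(C)C
Why: Enaminone formation from the methyl ketone and the amide acetal, followed by acid-induced addition of the phenol and loss of dimethylamine, is the standard chromone synthesis from 2-hydroxyacetophenones.

**Step 11**
Reactants: 14 {4-[((2S)-5,7-bis(benzyloxy)-2-[4-(benzyloxy)phenyl]-4-oxochroman-6-yl)oxy]phenyl}boronic acid; 16 5,7-bis(benzyloxy)-4H-chromen-4-one (2 equiv)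
Product: 17 (2S)-5,7-bis(benzyloxy)-2-{4-[((2S)-5,7-bis(benzyloxy)-2-[4-(benzyloxy)phenyl]-4-oxochroman-6-yl)oxy]phenyl}chroman-4-one
Conditions: Pd(OCOCF3)2 (10 mol%), (R)-4-tert-butyl-2-(pyridin-2-yl)-4,5-dihydrooxazole (12 mol%), NH4PF6 (30 mol%), H2O (5 equiv), ClCH2CH2Cl, 60 °C
Reagents that add atoms: none
Why: Divalent-palladium-catalysed asymmetric conjugate addition of an arylboronic acid to a chromone (transmetalation, enantiofacial carbopalladation of C2=C3 directed by the pyridine-oxazoline ligand, protonolysis) should set C2 of unit 1 under catalyst control, far from the existing centre and without base, so that unit 2 is not disturbed.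

**Step 12**
Reactants: 17 (2S)-5,7-bis(benzyloxy)-2-{4-[((2S)-5,7-bis(benzyloxy)-2-[4-(benzyloxy)phenyl]-4-oxochroman-6-yl)oxy]phenyl}chroman-4-one
Product: 18 (2S)-5,7-dihydroxy-2-{4-[((2S)-5,7-dihydroxy-2-(4-hydroxyphenyl)-4-oxochroman-6-yl)oxy]phenyl}chroman-4-one (CNP0184214.1)
Conditions: H2 (1 atm), 10% Pd/C, EtOAc/MeOH, rt, short reaction time with monitoring
Reagents that add atoms: none
Why: Hydrogenolysis of the five aryl benzyl ethers under neutral conditions, stopped at full debenzylation before the slower cleavage of the benzylic C2–O1 bonds, should free the phenols without touching either C2 centre.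

**Compound list**
1 | 2,4,6-trihydroxyacetophenone | CC(=O)c1c(O)cc(O)cc1O | starting material
2 | 4,6-bis(benzyloxy)-2-hydroxyacetophenone | CC(=O)c1c(O)cc(OCc2ccccc2)cc1OCc1ccccc1 | intermediate
3 | potassium 3-acetyl-2,6-bis(benzyloxy)-4-hydroxyphenyl sulfate (formed in the flask, not isolated) | CC(=O)c1c(O)cc(OCc2ccccc2)c(OS(=O)(=O)[O-])c1OCc1ccccc1.[K+] | intermediate
4 | 4,6-bis(benzyloxy)-2,5-dihydroxyacetophenone | CC(=O)c1c(O)cc(OCc2ccccc2)c(O)c1OCc1ccccc1 | intermediate
5 | bis(4-bromophenyl)iodonium trifluoromethanesulfonate | Brc1ccc([I+]c2ccc(Br)cc2)cc1.[O-]S(=O)(=O)C(F)(F)F | starting material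
6 | 4,6-bis(benzyloxy)-5-(4-bromophenoxy)-2-hydroxyacetophenone | CC(=O)c1c(O)cc(OCc2ccccc2)c(Oc2ccc(Br)cc2)c1OCc1ccccc1 | intermediate
7 | 4-(benzyloxy)benzaldehyde | O=Cc1ccc(OCc2ccccc2)cc1 | starting material
8 | chloro[4-(benzyloxy)phenyl]methyl 2,2-dimethylpropanoate (racemic) | CC(C)(C)C(=O)OC(Cl)c1ccc(OCc2ccccc2)cc1 | intermediate
9 | [2-acetyl-3,5-bis(benzyloxy)-4-(4-bromophenoxy)phenoxy][4-(benzyloxy)phenyl]methyl 2,2-dimethylpropanoate (racemic) | CC(=O)c1c(OC(OC(=O)C(C)(C)C)c2ccc(OCc3ccccc3)cc2)cc(OCc2ccccc2)c(Oc2ccc(Br)cc2)c1OCc1ccccc1 | intermediate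
10 | {3,5-bis(benzyloxy)-4-(4-bromophenoxy)-2-[1-(tert-butyldimethylsilyloxy)ethenyl]phenoxy}[4-(benzyloxy)phenyl]methyl 2,2-dimethylpropanoate (racemic) | C=C(O[Si](C)(C)C(C)(C)C)c1c(OC(OC(=O)C(C)(C)C)c2ccc(OCc3ccccc3)cc2)cc(OCc2ccccc2)c(Oc2ccc(Br)cc2)c1OCc1ccccc1 | intermediate
11 | aryloxy oxocarbenium ion from 10 by loss of pivalate, paired with the catalyst anion (formed in the flask, not isolated) | C=C(O[Si](C)(C)C(C)(C)C)c1c([O+]=Cc2ccc(OCc3ccccc3)cc2)cc(OCc2ccccc2)c(Oc2ccc(Br)cc2)c1OCc1ccccc1 | intermediate
12 | (2S)-5,7-bis(benzyloxy)-2-[4-(benzyloxy)phenyl]-6-(4-bromophenoxy)chroman-4-one | O=C1C[C@@H](c2ccc(OCc3ccccc3)cc2)Oc2cc(OCc3ccccc3)c(Oc3ccc(Br)cc3)c(OCc3ccccc3)c21 | intermediate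
13 | (2S)-5,7-bis(benzyloxy)-2-[4-(benzyloxy)phenyl]-6-[4-(4,4,5,5-tetramethyl-1,3,2-dioxaborolan-2-yl)phenoxy]chroman-4-one | O=C1C[C@@H](c2ccc(OCc3ccccc3)cc2)Oc2cc(OCc3ccccc3)c(Oc3ccc(B4OC(C)(C)C(C)(C)O4)cc3)c(OCc3ccccc3)c21 | intermediate
14 | {4-[((2S)-5,7-bis(benzyloxy)-2-[4-(benzyloxy)phenyl]-4-oxochroman-6-yl)oxy]phenyl}boronic acid | O=C1C[C@@H](c2ccc(OCc3ccccc3)cc2)Oc2cc(OCc3ccccc3)c(Oc3ccc(B(O)O)cc3)c(OCc3ccccc3)c21 | intermediate
15 | (E)-1-[2,4-bis(benzyloxy)-6-hydroxyphenyl]-3-(dimethylamino)prop-2-en-1-one (formed in the flask, not isolated) | CN(C)/C=C/C(=O)c1c(O)cc(OCc2ccccc2)cc1OCc1ccccc1 | intermediate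
16 | 5,7-bis(benzyloxy)-4H-chromen-4-one | O=c1ccoc2cc(OCc3ccccc3)cc(OCc3ccccc3)c12 | intermediate
17 | (2S)-5,7-bis(benzyloxy)-2-{4-[((2S)-5,7-bis(benzyloxy)-2-[4-(benzyloxy)phenyl]-4-oxochroman-6-yl)oxy]phenyl}chroman-4-one | O=C1C[C@@H](c2ccc(Oc3c(OCc5ccccc5)cc4c(c3OCc3ccccc3)C(=O)C[C@@H](c3ccc(OCc5ccccc5)cc3)O4)cc2)Oc2cc(OCc3ccccc3)cc(OCc3ccccc3)c21 | intermediate
18 | (2S)-5,7-dihydroxy-2-{4-[((2S)-5,7-dihydroxy-2-(4-hydroxyphenyl)-4-oxochroman-6-yl)oxy]phenyl}chroman-4-one | O=C1C[C@@H](c2ccc(Oc3c(O)cc4c(c3O)C(=O)C[C@@H](c3ccc(O)cc3)O4)cc2)Oc2cc(O)cc(O)c21 | target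

**Totals**
Total step count: 12. Longest linear sequence: 10 steps (1, 2, 3, 5, 6, 7, 8, 9, 11, 12).

**Steps most likely to fail**

Step 7. The ion may form by loss of the aryloxy group instead of the pivalate, the cation may be captured intermolecularly, or the anion may discriminate poorly between the two faces. The fallback uses known chemistry and sets out from 6. Heating 6 with N,N-dimethylformamide dimethyl acetal should give the enaminone (E)-1-[2,4-bis(benzyloxy)-3-(4-bromophenoxy)-6-hydroxyphenyl]-3-(dimethylamino)prop-2-en-1-one F1 (not isolated), which HCl in CH2Cl2 should close to 5,7-bis(benzyloxy)-6-(4-bromophenoxy)-4H-chromen-4-one F2. Asymmetric conjugate addition of commercial 4-(benzyloxy)phenylboronic acid to F2 under the conditions of step 11 then forms the C2–aryl bond of unit 2; the aryl bromide should survive because the cycle stays at divalent palladium. The route is rejoined at 12.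

Step 5. Acyl transfer from the reagent to the phenoxide, benzylation at the free ring carbon, or ionisation and hydrolysis of the mixed acetal during isolation (and its exposure to strong base in step 6) may erode the precursor. The fallback sets out from 6 and introduces the acetal carbon at the ester oxidation level. Acylation with 4-(benzyloxy)benzoyl chloride (Et3N, DMAP, CH2Cl2) should give 2-acetyl-3,5-bis(benzyloxy)-4-(4-bromophenoxy)phenyl 4-(benzyloxy)benzoate F3. Soft enolisation (TBSOTf, Et3N, CH2Cl2, 0 °C), which generates no free enolate and so avoids a Baker–Venkataraman acyl shift, should give 3,5-bis(benzyloxy)-4-(4-bromophenoxy)-2-[1-(tert-butyldimethylsilyloxy)ethenyl]phenyl 4-(benzyloxy)benzoate F4. Reduction with i-Bu2AlH in CH2Cl2 at −78 °C should stop at the diisobutylaluminium hemiacetal F5 (not isolated), which is trapped with pivalic anhydride, pyridine and DMAP (reductive acylation of an ester to an alpha-acyloxy ether). The route is rejoined at 10, so step 6 is bypassed as well.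

Step 2. Sulfation of the sparingly soluble phenoxide may be incomplete, over-oxidation may give dark polymeric material, and benzyl groups may be lost in the hot acid hydrolysis. The fallback sets out from 2 and passes through the quinone oxidation level. Teuber oxidation with potassium nitrosodisulfonate K2[ON(SO3)2] (KH2PO4 buffer, H2O/CH2Cl2, Bu4NHSO4 as phase-transfer catalyst) should give 2-acetyl-3,5-bis(benzyloxy)-1,4-benzoquinone F6. Reduction with Na2S2O4 in EtOAc/H2O returns to the route at 4.

**Further compounds**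
F1 | step 7 | (E)-1-[2,4-bis(benzyloxy)-3-(4-bromophenoxy)-6-hydroxyphenyl]-3-(dimethylamino)prop-2-en-1-one | CN(C)/C=C/C(=O)c1c(O)cc(OCc2ccccc2)c(Oc2ccc(Br)cc2)c1OCc1ccccc1
F2 | step 7 | 5,7-bis(benzyloxy)-6-(4-bromophenoxy)-4H-chromen-4-one | O=c1ccoc2cc(OCc3ccccc3)c(Oc3ccc(Br)cc3)c(OCc3ccccc3)c12
F3 | step 5 | 2-acetyl-3,5-bis(benzyloxy)-4-(4-bromophenoxy)phenyl 4-(benzyloxy)benzoate | CC(=O)c1c(OC(=O)c2ccc(OCc3ccccc3)cc2)cc(OCc2ccccc2)c(Oc2ccc(Br)cc2)c1OCc1ccccc1
F4 | step 5 | 3,5-bis(benzyloxy)-4-(4-bromophenoxy)-2-[1-(tert-butyldimethylsilyloxy)ethenyl]phenyl 4-(benzyloxy)benzoate | C=C(O[Si](C)(C)C(C)(C)C)c1c(OC(=O)c2ccc(OCc3ccccc3)cc2)cc(OCc2ccccc2)c(Oc2ccc(Br)cc2)c1OCc1ccccc1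
F5 | step 5 | diisobutylaluminium hemiacetal of F4, {3,5-bis(benzyloxy)-4-(4-bromophenoxy)-2-[1-(tert-butyldimethylsilyloxy)ethenyl]phenoxy}[4-(benzyloxy)phenyl]methoxy(diisobutyl)aluminium | C=C(O[Si](C)(C)C(C)(C)C)c1c(OC(O[Al](CC(C)C)CC(C)C)c2ccc(OCc3ccccc3)cc2)cc(OCc2ccccc2)c(Oc2ccc(Br)cc2)c1OCc1ccccc1
F6 | step 2 | 2-acetyl-3,5-bis(benzyloxy)-1,4-benzoquinone | CC(=O)C1=C(OCc2ccccc2)C(=O)C(OCc2ccccc2)=CC1=O
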